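The target is cut at the C3–C3a bond, between the benzylic carbon of ring B (C1–O2–C3–C3a–C6a) and the hydroxylated ring-fusion carbon. It is made by a dirhodium-catalysed carbenoid C–H insertion: ring A is prepared as a cis-disubstituted α-diazo-γ-butyrolactone (C4 still a carbonyl, diazo group at the future C3a) whose C6a arm ends in an ArCH2–O group. The step exploits the C3–H bond, activated by its aryl group and by O2 and in a 1,5 relationship to the carbenoid carbon. In one operation it closes ring B, fixes the cis ring fusion and places the C3 aryl group endo. The lactone stereocentres come from one catalytic asymmetric allylation; enolate hydroxylation at C3a and lactone-to-ether adjustment follow.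

Key step: step 6

Remark (stereochemistry): the SMILES places both aryl groups on the concave face, trans to the ring-fusion OH and H, i.e. (3S,3aS,6R,6aR). The route is built for this all-endo isomer and uses no acid once the bicycle is complete.

Remark (notation): target atoms are numbered as in furo[3,4-c]furan; ring A = C3a–C4–O5–C6–C6a, ring B = C1–O2–C3–C3a–C6a. Ar = 4-(benzyloxy)-3-methoxyphenyl. In step 2 the catalyst enantiomer is the one that directs addition to the Re face of the aldehyde.

Step 1
Reactants: 1 [4-(benzyloxy)-3-methoxyphenyl]methanol (ArCH2OH); 2 (Z)-1,4-dichlorobut-2-ene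
Product: 3 1-(benzyloxy)-4-({[(2Z)-4-chlorobut-2-en-1-yl]oxy}methyl)-2-methoxybenzene
Conditions: NaH, THF/DMF, 0 °C to rt, 2 in fourfold excess
Reagents that add atoms: none
Why: Williamson ether synthesis: the alkoxide of 1 displaces one primary allylic chloride of 2 by SN2, which keeps the Z double bond, and the excess of 2 should hold back double substitution.

Step 2
Reactants: 3 Z-allylic chloride; 4 4-(benzyloxy)-3-methoxybenzaldehyde (ArCHO)
Product: 6 (1R,2R)-1-Ar-2-[(ArCH2O)methyl]but-3-en-1-ol, via allyltrichlorosilane 5 (not isolated)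
Conditions: HSiCl3, CuCl (5 mol %), iPr2NEt, Et2O, rt; filter, concentrate; then 4, chiral 2,2′-bipyrrolidine-derived bisphosphoramide with a pentamethylene tether (5 mol %, Re-face-selective enantiomer), iPr2NEt, CH2Cl2, −78 °C; aq. NaHCO3
Reagents that add atoms: none
Why: Copper-catalysed silylation of the allylic chloride should give the linear Z-allyltrichlorosilane with retention of geometry, and the Lewis-base-catalysed allylation of 4 (Sakurai–Hosomi type, closed chair transition state at hexacoordinate silicon) transfers the Z geometry into the syn relationship while the chiral phosphoramide selects the Re face of the aldehyde, so both stereocentres (1R,2R) are set here.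

Step 3
Reactants: 6 syn homoallylic alcohol
Product: 7 (1R,2R)-1-Ar-2-[(ArCH2O)methyl]butane-1,4-diol
Conditions: 9-BBN (2.5 equiv), THF, 0 °C to rt; then NaOH, H2O2, 0 °C
Reagents that add atoms: hydrogen peroxide, OO
Why: Hydroboration–oxidation with the bulky borane places boron on the terminal alkene carbon, so the primary alcohol forms without touching either stereocentre.

Step 4
Reactants: 7 1,4-diol
Product: 8 (4R,5R)-5-Ar-4-[(ArCH2O)methyl]oxolan-2-one
Conditions: TEMPO (20 mol %), PhI(OAc)2, CH2Cl2, rt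
Reagents that add atoms: none
Why: Oxoammonium (TEMPO) oxidation takes the primary alcohol first, the aldehyde is caught as the five-membered lactol by the benzylic hydroxyl and oxidised on to the lactone (oxidative lactonisation), so the syn diol maps onto the cis-4,5-disubstituted lactone without any bond to a stereocentre being broken.

Step 5
Reactants: 8 cis-lactone
Product: 10 (4R,5R)-5-Ar-4-[(ArCH2O)methyl]-3-diazooxolan-2-one, via trifluoroacetyl lactone 9 (not isolated)
Conditions: LiN(SiMe3)2, THF, −78 °C; CF3CO2CH2CF3; aq. NH4Cl; then 4-acetamidobenzenesulfonyl azide, Et3N, H2O (1 equiv), MeCN, rt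
Reagents that add atoms: 4-acetamidobenzenesulfonyl azide, CC(=O)Nc1ccc(cc1)S(=O)(=O)N=[N+]=[N-]
Why: Detrifluoroacetylative diazo transfer (Regitz-type): Claisen trifluoroacetylation activates the α-CH2 and the sulfonyl azide then delivers N2 with loss of the trifluoroacetyl group, while C-4 and C-5 are not acidic and stay as set.

Step 6
Reactants: 10 α-diazo lactone
Product: 11 (3R,3aR,6R,6aS)-3,6-di-Ar-tetrahydro-1H,3H-furo[3,4-c]furan-1-one
Conditions: Rh2(OAc)4 (2 mol %), CH2Cl2, 4 Å molecular sieves, rt, slow addition of 10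
Reagents that add atoms: none
Why: Rh2(OAc)4 turns the diazo group into an electrophilic divalent-rhodium carbenoid at C-3 of the lactone, which inserts through a concerted, hydride-transfer-like three-centre transition state into the benzylic C–H bond of the ether arm and forms the C6–C6a bond of 11 (C3–C3a of the target); this is the known intramolecular carbenoid C–H insertion of α-diazo-γ-butyrolactones into benzyl ether C–H bonds. Ring B closes as a 1,5-insertion, i.e. through a five-membered ring, the kinetically preferred size for such carbenoids. The ring-fusion centre C6a is controlled by the tether: the arm on C-4 can reach the carbenoid only from its own face, so the bicycle is cis-fused. The benzylic centre C6 is controlled by the catalyst: in the insertion transition state the aryl group turns away from the carboxylate wall of the dirhodium core on the convex side and ends on the concave (endo) face, trans to H-6a. The step needs site selectivity over 1,2-hydride shift to the butenolide, oxonium-ylide formation and attack on the arenes; this is secured by the double activation of the target C–H bond (aryl group and ether oxygen) and its 1,5 relationship to the carbenoid carbon.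

Step 7
Reactants: 11 endo,endo-furofuranone
Product: 12 (3R,3aR,6S,6aR)-3,6-di-Ar-6a-hydroxytetrahydro-1H,3H-furo[3,4-c]furan-1-one
Conditions: KN(SiMe3)2, THF, −78 °C; 2-(benzenesulfonyl)-3-phenyloxaziridine, −78 °C; aq. NH4Cl
Reagents that add atoms: 2-(benzenesulfonyl)-3-phenyloxaziridine, O=S(=O)(c1ccccc1)N1OC1c1ccccc1
Why: Davis enolate hydroxylation: the potassium enolate is planar at the ring-fusion carbon and only the cis-fused bicycle can re-form, so oxygen is delivered on the convex face and the hydroxyl takes the place of H-6a, while the low temperature should keep the enolate from opening ring B by loss of the β-alkoxide.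

Step 8
Reactants: 12 α-hydroxy lactone
Product: 13 (2S,3S,4R)-2-Ar-4-[(R)-Ar(hydroxy)methyl]-3-(hydroxymethyl)oxolan-3-ol
Conditions: LiAlH4, THF, 0 °C; aq. NaOH work-up
Reagents that add atoms: none
Why: Hydride reduction of the lactone to the diol (LiAlH4 reduction) breaks only the acyl C–O bond, so all four stereocentres are untouched.

Step 9
Reactants: 13 triol
Product: 16 (3S,3aS,6R,6aR)-3,6-di-Ar-tetrahydro-1H,3H-furo[3,4-c]furan-3a(4H)-ol, via primary tosylate 14 (not isolated), via spiro-epoxide 15 (not isolated)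
Conditions: Bu2SnO (5 mol %), TsCl (1.05 equiv), Et3N, CH2Cl2, 0 °C; then NaH, THF, 0 to 40 °C
Reagents that add atoms: none
Why: Tin-acetal-catalysed sulfonylation should pick the primary hydroxyl of the 1,2-diol unit, the neighbouring tertiary alkoxide then closes the spiro-epoxide and the benzylic alkoxide opens it at its CH2 carbon (intramolecular Williamson-type etherification forming ring A), so no bond to a stereocentre is broken and the C6 aryl group stays endo.

Step 10
Reactants: 16 dibenzyl ether of the target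
Product: 17 (3S,3aS,6R,6aR)-3,6-bis(4-hydroxy-3-methoxyphenyl)tetrahydro-1H,3H-furo[3,4-c]furan-3a(4H)-ol
Conditions: H2 (1 atm), 10 % Pd/C, EtOAc, rt, stopped at full conversion; purification on neutral silica
Reagents that add atoms: none
Why: Catalytic hydrogenolysis of the two aryl benzyl ethers under neutral, aprotic conditions should be much faster than cleavage of the ring benzylic C–O bonds, and the absence of acid protects the endo aryl groups from epimerisation.

Compound list
1 | [4-(benzyloxy)-3-methoxyphenyl]methanol | OCc1ccc(OCc2ccccc2)c(OC)c1 | starting material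
2 | (Z)-1,4-dichlorobut-2-ene | ClC/C=C\CCl | starting material
3 | 1-(benzyloxy)-4-({[(2Z)-4-chlorobut-2-en-1-yl]oxy}methyl)-2-methoxybenzene | ClC/C=C\COCc1ccc(OCc2ccccc2)c(OC)c1 | intermediate
4 | 4-(benzyloxy)-3-methoxybenzaldehyde | O=Cc1ccc(OCc2ccccc2)c(OC)c1 | starting material
5 | trichloro[(2Z)-4-(ArCH2O)but-2-en-1-yl]silane | Cl[Si](Cl)(Cl)C/C=C\COCc1ccc(OCc2ccccc2)c(OC)c1 | intermediate (not isolated)
6 | (1R,2R)-1-Ar-2-[(ArCH2O)methyl]but-3-en-1-ol (syn) | COc1cc([C@H](O)[C@@H](COCc2ccc(OCc3ccccc3)c(OC)c2)C=C)ccc1OCc1ccccc1 | intermediate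
7 | (1R,2R)-1-Ar-2-[(ArCH2O)methyl]butane-1,4-diol | COc1cc([C@H](O)[C@@H](COCc2ccc(OCc3ccccc3)c(OC)c2)CCO)ccc1OCc1ccccc1 | intermediate
8 | (4R,5R)-5-Ar-4-[(ArCH2O)methyl]oxolan-2-one (cis) | COc1cc([C@@H]2OC(=O)C[C@@H]2COCc2ccc(OCc3ccccc3)c(OC)c2)ccc1OCc1ccccc1 | intermediate
9 | (4R,5R)-5-Ar-4-[(ArCH2O)methyl]-3-(trifluoroacetyl)oxolan-2-one (C-3 unassigned) | COc1cc([C@@H]2OC(=O)C(C(=O)C(F)(F)F)[C@@H]2COCc2ccc(OCc3ccccc3)c(OC)c2)ccc1OCc1ccccc1 | intermediate (not isolated)
10 | (4R,5R)-5-Ar-4-[(ArCH2O)methyl]-3-diazooxolan-2-one | COc1cc([C@@H]2OC(=O)C(=[N+]=[N-])[C@@H]2COCc2ccc(OCc3ccccc3)c(OC)c2)ccc1OCc1ccccc1 | intermediate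
11 | (3R,3aR,6R,6aS)-3,6-di-Ar-tetrahydro-1H,3H-furo[3,4-c]furan-1-one (cis-fused, both aryl groups endo) | COc1cc([C@@H]2OC(=O)[C@H]3[C@@H]2CO[C@H]3c2ccc(OCc4ccccc4)c(OC)c2)ccc1OCc1ccccc1 | intermediate
12 | (3R,3aR,6S,6aR)-3,6-di-Ar-6a-hydroxytetrahydro-1H,3H-furo[3,4-c]furan-1-one | COc1cc([C@@H]2OC(=O)[C@@]3(O)[C@@H]2CO[C@H]3c2ccc(OCc4ccccc4)c(OC)c2)ccc1OCc1ccccc1 | intermediate
13 | (2S,3S,4R)-2-Ar-4-[(R)-Ar(hydroxy)methyl]-3-(hydroxymethyl)oxolan-3-ol | COc1cc([C@H](O)[C@H]2CO[C@@H](c3ccc(OCc4ccccc4)c(OC)c3)[C@@]2(O)CO)ccc1OCc1ccccc1 | intermediate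
14 | primary 4-methylbenzenesulfonate of 13 (sulfonate on the hydroxymethyl group; centres as in 13) | COc1cc([C@H](O)[C@H]2CO[C@@H](c3ccc(OCc4ccccc4)c(OC)c3)[C@@]2(O)COS(=O)(=O)c2ccc(C)cc2)ccc1OCc1ccccc1 | intermediate (not isolated)
15 | (R)-Ar[(3S,4S,7R)-4-Ar-1,5-dioxaspiro[2.4]heptan-7-yl]methanol (spiro-epoxide) | COc1cc([C@H](O)[C@H]2CO[C@@H](c3ccc(OCc4ccccc4)c(OC)c3)[C@@]23CO3)ccc1OCc1ccccc1 | intermediate (not isolated)
16 | (3S,3aS,6R,6aR)-3,6-di-Ar-tetrahydro-1H,3H-furo[3,4-c]furan-3a(4H)-ol | COc1cc([C@@H]2OC[C@@]3(O)[C@@H]2CO[C@H]3c2ccc(OCc4ccccc4)c(OC)c2)ccc1OCc1ccccc1 | intermediate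
17 | (3S,3aS,6R,6aR)-3,6-bis(4-hydroxy-3-methoxyphenyl)tetrahydro-1H,3H-furo[3,4-c]furan-3a(4H)-ol | COc1cc([C@@H]2OC[C@@]3(O)[C@@H]2CO[C@H]3c2ccc(O)c(OC)c2)ccc1O | target

Total step count: 10. Longest linear sequence: 10 steps (from 1 or 2 to 17; aldehyde 4 enters in step 2).

Steps most likely to fail

Step 6. The carbenoid may be diverted by 1,2-hydride shift or by ylide formation at the ether oxygen, or it may insert with eroded endo selectivity because the cis aryl group of ring A crowds the concave face. The fallback sets out from lactone 8 and comes back at 11. Oxidative cleavage of the electron-rich benzylic ether (DDQ, CH2Cl2/pH 7 buffer) gives hydroxymethyl lactone F1. Acylation with 4-(benzyloxy)-3-methoxybenzoyl chloride (pyridine, DMAP) gives aroyl ester F2. LiN(SiMe3)2 (2 equiv, THF, −78 °C) forms the lactone enolate, which attacks the ester carbonyl intramolecularly (Claisen-type O-to-C acyl transfer, again joining the same two carbons in a ring-closing event) and after work-up rests as cyclic hemiketal F3. Ionic hydrogenation (Et3SiH, BF3·OEt2, CH2Cl2, −78 °C) then delivers hydride to the oxocarbenium ion from the convex face, which leaves the aryl group endo and gives 11.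

Step 7. The enolate may lose the β-alkoxide (opening ring B and scrambling the endo benzylic centre) or be captured by the sulfonimine by-product. The fallback sets out from 11 and comes back at 12. LiN(SiMe3)2 is added to 11 in the presence of Me3SiCl at −78 °C (internal quench), so the enolate is trapped as it forms to give silyl ketene acetal F4. This is oxidised under neutral conditions with dimethyldioxirane in acetone at −78 °C (Rubottom oxidation) and desilylated with Bu4NF/AcOH to give 12.

Step 2. The Z geometry may erode during silylation, or the chelating ether arm and the electron-rich aldehyde may loosen the closed transition state, lowering syn and facial selectivity. The fallback replaces catalyst control by auxiliary control; it sets out from 1 and 4 and comes back at 6.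
- Alcohol 1 is added to (R)-3-acryloyl-4-benzyl-1,3-oxazolidin-2-one (PBu3 cat., oxa-Michael addition) to give imide F5.
- Its dibutylboron enolate (Bu2BOTf, iPr2NEt, CH2Cl2, −78 °C) adds to aldehyde 4 (Evans syn-aldol) to give aldol adduct F6, with the (2R,3R) configuration set by the auxiliary.
- AlMe3/MeNHOMe·HCl gives Weinreb amide F7, and TBSOTf/2,6-lutidine gives silyl ether F8.
- iBu2AlH (−78 °C) gives aldehyde F9, and Ph3P=CH2 gives silyl-protected alkene F10.
- Bu4NF returns 6.

Further compounds
F1 | step 6 | (4R,5R)-5-Ar-4-(hydroxymethyl)oxolan-2-one | COc1cc([C@@H]2OC(=O)C[C@@H]2CO)ccc1OCc1ccccc1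
F2 | step 6 | [(2R,3R)-2-Ar-5-oxooxolan-3-yl]methyl 4-(benzyloxy)-3-methoxybenzoate | COc1cc([C@@H]2OC(=O)C[C@@H]2COC(=O)c2ccc(OCc3ccccc3)c(OC)c2)ccc1OCc1ccccc1
F3 | step 6 | (3R,3aR,6aS)-3,6-di-Ar-6-hydroxytetrahydro-1H,3H-furo[3,4-c]furan-1-one (cyclic hemiketal, C6 unassigned) | COc1cc([C@@H]2OC(=O)[C@H]3[C@@H]2COC3(O)c2ccc(OCc4ccccc4)c(OC)c2)ccc1OCc1ccccc1
F4 | step 7 | trimethylsilyl ketene acetal of 11 (C1=C6a double bond, other centres as in 11) | COc1cc([C@@H]2OC(O[Si](C)(C)C)=C3[C@@H]2CO[C@H]3c2ccc(OCc4ccccc4)c(OC)c2)ccc1OCc1ccccc1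
F5 | step 2 | (R)-4-benzyl-3-[3-(ArCH2O)propanoyl]-1,3-oxazolidin-2-one | O=C(CCOCc1ccc(OCc2ccccc2)c(OC)c1)N1[C@H](Cc2ccccc2)COC1=O
F6 | step 2 | (R)-4-benzyl-3-{(2R,3R)-3-Ar-3-hydroxy-2-[(ArCH2O)methyl]propanoyl}-1,3-oxazolidin-2-one | COc1cc([C@H](O)[C@@H](COCc2ccc(OCc3ccccc3)c(OC)c2)C(=O)N2[C@H](Cc3ccccc3)COC2=O)ccc1OCc1ccccc1
F7 | step 2 | (2R,3R)-3-Ar-3-hydroxy-N-methoxy-N-methyl-2-[(ArCH2O)methyl]propanamide | COc1cc([C@H](O)[C@@H](COCc2ccc(OCc3ccccc3)c(OC)c2)C(=O)N(C)OC)ccc1OCc1ccccc1
F8 | step 2 | (2R,3R)-3-Ar-3-[(tert-butyldimethylsilyl)oxy]-N-methoxy-N-methyl-2-[(ArCH2O)methyl]propanamide | COc1cc([C@H](O[Si](C)(C)C(C)(C)C)[C@@H](COCc2ccc(OCc3ccccc3)c(OC)c2)C(=O)N(C)OC)ccc1OCc1ccccc1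
F9 | step 2 | (2R,3R)-3-Ar-3-[(tert-butyldimethylsilyl)oxy]-2-[(ArCH2O)methyl]propanal | COc1cc([C@H](O[Si](C)(C)C(C)(C)C)[C@@H](COCc2ccc(OCc3ccccc3)c(OC)c2)C=O)ccc1OCc1ccccc1
F10 | step 2 | tert-butyldimethylsilyl ether of 6, (1R,2R) | COc1cc([C@H](O[Si](C)(C)C(C)(C)C)[C@@H](COCc2ccc(OCc3ccccc3)c(OC)c2)C=C)ccc1OCc1ccccc1
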